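**Retrosynthetic overview**

Eudesmane numbering is used for the decalin (ring A: C1–C5 and C10; ring B: C5–C10; C11 = carbinol carbon on C7, C14 = angular methyl on C10, C15 = methyl on C4). Late disconnections: the aryl–allyl and aryl–aryl bonds of the honokiol unit (Suzuki couplings), the two methyl groups on C11 (ester), and the tertiary C4–O–aryl bond (arylation of the C4 alkoxide with a diaryliodonium salt).
The C4 carbinol comes from a C4=C15 methylidene group (hydration from the α face), the C7 hydrogen from a C6=C7 enoate (conjugate reduction, equatorial ester), and the C14 methyl from an angular formyl group.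
Key disconnection: ring B is then a cyclohexene with its double bond at C6=C7, flanked by the bonds C5–C10 and C8–C9. Cleaving both gives a diene C5=C6–C7=C8 and an alkene C9=C10 that remain joined through C4 and the C1–C3 chain of ring A, so one intramolecular Diels–Alder reaction of an acyclic, achiral tetraenal closes rings A and B together. The enabling feature is that quaternary C10 carries C14, which at the aldehyde level makes C9=C10 a 2-alkylacrolein (activation and a binding site for a chiral Lewis acid), while C7 carries C11, which at the ester level sits on the inner diene carbon.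
Ring order: rings A and B together in step 5; the two benzene rings are bought and joined to the core last. The tetraenal is made in four steps from hept-6-yn-1-ol.

Key step: step 5

Assumption: the sense of asymmetric induction in step 5 is taken from the accepted binding model for 2-substituted acroleins on cationic oxazaborolidines; the (S)-prolinol-derived catalyst is written, and if that model assigns the opposite face for this tethered substrate, its equally available mirror image is the one meant.

**Route**

Step 1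
Reactants: 1 hept-6-yn-1-ol
Product: 2 6-methylideneoct-7-en-1-ol
Conditions: ethylene (1 atm), (H2IMes)(PCy3)Cl2Ru=CHPh (second-generation Grubbs catalyst, 5 mol %), CH2Cl2, rt
Reagents that add atoms: ethylene, C=C
Why: Cross enyne metathesis of a terminal alkyne with ethylene should convert the triple bond into a 2-substituted buta-1,3-diene with all atoms retained, and the free primary alcohol is tolerated.

Step 2
Reactants: 2 6-methylideneoct-7-en-1-ol; 3 methyl 2-bromoprop-2-enoate
Product: 4 methyl (3E)-10-hydroxy-2,5-dimethylidenedec-3-enoate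
Conditions: Pd(OAc)2 (5 mol %), Bu4NCl, K2CO3, DMF, 40 °C, dark, trace BHT
Reagents that add atoms: none
Why: Heck reaction: the alkenylpalladium species should add to the unsubstituted vinyl terminus of the diene (the 1,1-disubstituted terminus is more hindered), and syn β-hydride elimination from the allylpalladium intermediate should give the (E)-triene.

Step 3
Reactants: 4 methyl (3E)-10-hydroxy-2,5-dimethylidenedec-3-enoate
Product: 5 methyl (3E)-2,5-dimethylidene-10-oxodec-3-enoate
Conditions: Dess–Martin periodinane, CH2Cl2, 0 °C to rt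
Reagents that add atoms: none
Why: Dess–Martin oxidation of the primary alcohol stops at the aldehyde under neutral conditions that leave the triene ester untouched.

Step 4
Reactants: 5 methyl (3E)-2,5-dimethylidene-10-oxodec-3-enoate
Product: 7 methyl (3E)-9-formyl-2,5-dimethylidenedeca-3,9-dienoate, via Mannich base 6 (not isolated)
Conditions: [Me2N=CH2]I (Eschenmoser's salt), Et3N, CH2Cl2, 0 °C to rt; filtered cold through silica and used at once
Reagents that add atoms: N,N-dimethylmethyleneiminium iodide (Eschenmoser's salt), C=[N+](C)C.[I-]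
Why: Mannich α-methylenation: the aldehyde has a single enolisable CH2, and aminomethylation followed by loss of dimethylamine should give the 2-alkylacrolein at room temperature, below the onset of the uncatalysed cycloaddition.

Step 5
Reactants: 7 methyl (3E)-9-formyl-2,5-dimethylidenedeca-3,9-dienoate
Product: 8 methyl (4aS,8aS)-4a-formyl-8-methylidene-3,4,4a,5,6,7,8,8a-octahydronaphthalene-2-carboxylate
Conditions: (S)-3,3-diphenyl-1-(2-methylphenyl)tetrahydro-1H,3H-pyrrolo[1,2-c][1,3,2]oxazaborole (20 mol %) activated with HN(SO2CF3)2 (16 mol %), CH2Cl2 (0.01 M), −78 to −20 °C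
Reagents that add atoms: none
Why: Binding of the formyl oxygen to the cationic boron Lewis acid lowers the LUMO of the C9=C10 alkene, and a concerted, asynchronous intramolecular [4+2] cycloaddition with the C5=C6–C7=C8 diene forms C8–C9 (more advanced) and C5–C10 in one operation. The closest known reaction types are the oxazaborolidinium-catalysed enantioselective Diels–Alder reaction of 2-substituted acroleins and the Lewis acid-catalysed type 1 intramolecular Diels–Alder reaction of 1,7,9-decatrienes. Ring B closes as the cyclohexene of the cycloaddition itself, and ring A closes at the same time through the C5–C10 bond as the fused six-membered ring spanned by the four-atom tether C1–C4 in a chair-like arrangement. The trans relation of the C10 formyl group and the C5 hydrogen follows from the endo position of the Lewis acid-bound formyl group, which places the tether exo, together with the (E) geometry of C5=C6. The absolute configuration is set by the catalyst, which holds the s-trans enal through the B–O bond and a formyl C–H···O contact and covers one face, so that C5 should add to the Si face of C10. The step needs regio-, peri-, endo and facial selectivity: the tether and the matched polarisation (largest diene coefficient at C8 next to the ester-bearing C7, meeting the enal β-carbon C9) fix the regiochemistry, the bridged alternative through the C15=C4–C5=C6 diene is strained, and high dilution at low temperature should hold back dimerisation of the 2-carbomethoxy diene and the racemic background reaction.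

Step 6
Reactants: 8 methyl (4aS,8aS)-4a-formyl-8-methylidene-3,4,4a,5,6,7,8,8a-octahydronaphthalene-2-carboxylate
Product: 10 methyl (4aR,8aS)-4a-methyl-8-methylidene-3,4,4a,5,6,7,8,8a-octahydronaphthalene-2-carboxylate, via tosylhydrazone 9 (not isolated)
Conditions: TsNHNH2, MeOH, rt; evaporate; catecholborane, CHCl3, 0 °C; then NaOAc·3H2O, reflux
Reagents that add atoms: none
Why: Tosylhydrazone formation and catecholborane reduction (a mild Wolff–Kishner variant) should turn the neopentyl aldehyde into the angular methyl group without reducing the enoate or moving either double bond; no stereocentre is touched (the descriptor at C4a changes only by priority).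

Step 7
Reactants: 10 methyl (4aR,8aS)-4a-methyl-8-methylidene-3,4,4a,5,6,7,8,8a-octahydronaphthalene-2-carboxylate
Product: 12 methyl (2R,4aR,8aS)-4a-methyl-8-methylidenedecahydronaphthalene-2-carboxylate, via C-2 epimer 11 (not isolated)
Conditions: Mg turnings, MeOH, 0 °C to rt; then NaOMe (cat.), MeOH, 40 °C
Reagents that add atoms: none
Why: Dissolving-metal 1,4-reduction with Mg in methanol is specific for the conjugated ester (the isolated methylidene group is inert), and methoxide equilibration should place the ester equatorial (β) at C7 of the trans-decalin, so this centre is set under thermodynamic control.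

Step 8
Reactants: 12 methyl (2R,4aR,8aS)-4a-methyl-8-methylidenedecahydronaphthalene-2-carboxylate
Product: 14 methyl (2R,4aR,8R,8aR)-8-hydroxy-4a,8-dimethyldecahydronaphthalene-2-carboxylate, via tertiary hydroperoxide 13 (not isolated)
Conditions: Mn(dpm)3 (10 mol %; dpm = 2,2,6,6-tetramethylheptane-3,5-dionate), PhSiH3, O2 (1 atm), iPrOH/CH2Cl2, 0 °C; then PPh3
Reagents that add atoms: dioxygen, O=O
Why: Mukaiyama hydration: Markovnikov hydrogen-atom transfer to the methylidene carbon gives the tertiary C4 radical, which dioxygen should trap from the α (equatorial) face because the β-axial approach is blocked by the syn-axial C10 methyl group, giving the equatorial alcohol with the axial methyl (8R).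

Step 9
Reactants: 15 2-bromo-4-chloro-1-iodobenzene; 16 1,3,5-trimethoxybenzene
Product: 18 (2-bromo-4-chlorophenyl)(2,4,6-trimethoxyphenyl)iodonium 4-methylbenzenesulfonate, via hydroxy(tosyloxy)iodoarene 17 (not isolated)
Conditions: mCPBA, TsOH·H2O, MeCN, 55 °C; then 16, rt
Reagents that add atoms: 4-methylbenzenesulfonic acid, Cc1ccc(S(=O)(=O)O)cc1
Why: One-pot oxidation of the aryl iodide to a trivalent iodine species and electrophilic substitution of the electron-rich arene is the standard preparation of aryl(trimethoxyphenyl)iodonium salts.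

Step 10
Reactants: 14 methyl (2R,4aR,8R,8aR)-8-hydroxy-4a,8-dimethyldecahydronaphthalene-2-carboxylate; 18 (2-bromo-4-chlorophenyl)(2,4,6-trimethoxyphenyl)iodonium 4-methylbenzenesulfonate
Product: 20 methyl (2R,4aR,8R,8aR)-8-(2-bromo-4-chlorophenoxy)-4a,8-dimethyldecahydronaphthalene-2-carboxylate, via sodium alkoxide 19 (not isolated)
Conditions: NaH, toluene, 0 °C to rt; then 18, rt to 40 °C
Reagents that add atoms: none
Why: Metal-free O-arylation of a tertiary alkoxide with a diaryliodonium salt (ligand coupling at trivalent iodine): the electron-poor, ortho-substituted aryl group should transfer in preference to the trimethoxyphenyl dummy, the C4–O bond is not broken so C4 keeps its configuration, and the ester keeps the C11 oxygen masked so only one alkoxide is present.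

Step 11
Reactants: 20 methyl (2R,4aR,8R,8aR)-8-(2-bromo-4-chlorophenoxy)-4a,8-dimethyldecahydronaphthalene-2-carboxylate
Product: 22 2-[(2R,4aR,8R,8aR)-8-(2-bromo-4-chlorophenoxy)-4a,8-dimethyldecahydronaphthalen-2-yl]propan-2-ol, via methyl ketone 21 (not isolated)
Conditions: MeMgBr (4 equiv), THF, 0 °C to rt; then water (pH 7 buffer)
Reagents that add atoms: methylmagnesium bromide, C[Mg]Br
Why: Double Grignard addition to the methyl ester gives the dimethylcarbinol; MeMgBr does not exchange with the aryl halides at this temperature, and the C7 centre stays equatorial.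

Step 12
Reactants: 23 4-bromo-2-(prop-2-en-1-yl)phenol; 24 bis(pinacolato)diboron
Product: 25 2-(prop-2-en-1-yl)-4-(4,4,5,5-tetramethyl-1,3,2-dioxaborolan-2-yl)phenol
Conditions: Pd(dppf)Cl2 (3 mol %), KOAc, 1,4-dioxane, 85 °C
Reagents that add atoms: none
Why: Miyaura borylation of the aryl bromide tolerates the free phenol and, with the weak acetate base, should leave the allyl group in place.

Step 13
Reactants: 22 2-[(2R,4aR,8R,8aR)-8-(2-bromo-4-chlorophenoxy)-4a,8-dimethyldecahydronaphthalen-2-yl]propan-2-ol; 25 2-(prop-2-en-1-yl)-4-(4,4,5,5-tetramethyl-1,3,2-dioxaborolan-2-yl)phenol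
Product: 26 2-[(2R,4aR,8R,8aR)-8-{[5-chloro-4'-hydroxy-3'-(prop-2-en-1-yl)-[1,1'-biphenyl]-2-yl]oxy}-4a,8-dimethyldecahydronaphthalen-2-yl]propan-2-ol
Conditions: Pd(OAc)2 (5 mol %), SPhos (10 mol %), K3PO4, toluene/H2O, 80 °C, 1.1 equiv of 25
Reagents that add atoms: none
Why: Suzuki–Miyaura coupling: oxidative addition at C–Br is much faster than at C–Cl, the bulky biarylphosphine copes with the ortho tertiary alkoxy group, and the free phenol and tertiary alcohol are tolerated.

Step 14
Reactants: 26 2-[(2R,4aR,8R,8aR)-8-{[5-chloro-4'-hydroxy-3'-(prop-2-en-1-yl)-[1,1'-biphenyl]-2-yl]oxy}-4a,8-dimethyldecahydronaphthalen-2-yl]propan-2-ol; 27 4,4,5,5-tetramethyl-2-(prop-2-en-1-yl)-1,3,2-dioxaborolane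
Product: 28 2-[(2R,4aR,8R,8aR)-8-{[4'-hydroxy-3',5-di(prop-2-en-1-yl)-[1,1'-biphenyl]-2-yl]oxy}-4a,8-dimethyldecahydronaphthalen-2-yl]propan-2-ol (CNP0219722.1)
Conditions: Pd(OAc)2 (5 mol %), XPhos (10 mol %), K3PO4, THF/H2O, 60 °C
Reagents that add atoms: none
Why: Suzuki–Miyaura allylation of the electron-rich aryl chloride with the allylboronate and a bulky biarylphosphine; the mild temperature should limit isomerisation of the allyl groups to propenyl groups.

**Compound list**

1 | hept-6-yn-1-ol | OCCCCCC#C | starting material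
2 | 6-methylideneoct-7-en-1-ol | OCCCCCC(=C)C=C | intermediate
3 | methyl 2-bromoprop-2-enoate | C=C(Br)C(=O)OC | starting material
4 | methyl (3E)-10-hydroxy-2,5-dimethylidenedec-3-enoate | OCCCCCC(=C)/C=C/C(=C)C(=O)OC | intermediate
5 | methyl (3E)-2,5-dimethylidene-10-oxodec-3-enoate | O=CCCCCC(=C)/C=C/C(=C)C(=O)OC | intermediate
6 | methyl (3E)-9-[(dimethylamino)methyl]-2,5-dimethylidene-10-oxodec-3-enoate (racemic Mannich base) | CN(C)CC(C=O)CCCC(=C)/C=C/C(=C)C(=O)OC | intermediate
7 | methyl (3E)-9-formyl-2,5-dimethylidenedeca-3,9-dienoate | O=CC(=C)CCCC(=C)/C=C/C(=C)C(=O)OC | intermediate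
8 | methyl (4aS,8aS)-4a-formyl-8-methylidene-3,4,4a,5,6,7,8,8a-octahydronaphthalene-2-carboxylate (trans-fused; angular formyl β, ring-fusion H α) | C=C2CCC[C@]3(C=O)CCC(C(=O)OC)=C[C@H]32 | intermediate
9 | methyl (4aS,8aS)-8-methylidene-4a-{(E)-[2-(4-methylbenzenesulfonyl)hydrazinylidene]methyl}-3,4,4a,5,6,7,8,8a-octahydronaphthalene-2-carboxylate | C=C2CCC[C@]3(/C=N/NS(=O)(=O)c4ccc(C)cc4)CCC(C(=O)OC)=C[C@H]32 | intermediate
10 | methyl (4aR,8aS)-4a-methyl-8-methylidene-3,4,4a,5,6,7,8,8a-octahydronaphthalene-2-carboxylate | C=C2CCC[C@]3(C)CCC(C(=O)OC)=C[C@H]32 | intermediate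
11 | methyl (2S,4aR,8aS)-4a-methyl-8-methylidenedecahydronaphthalene-2-carboxylate (axial ester) | C=C2CCC[C@]3(C)CC[C@H](C(=O)OC)C[C@H]32 | intermediate
12 | methyl (2R,4aR,8aS)-4a-methyl-8-methylidenedecahydronaphthalene-2-carboxylate (equatorial ester) | C=C2CCC[C@]3(C)CC[C@@H](C(=O)OC)C[C@H]32 | intermediate
13 | methyl (2R,4aR,8R,8aR)-8-hydroperoxy-4a,8-dimethyldecahydronaphthalene-2-carboxylate | OO[C@]2(C)CCC[C@]3(C)CC[C@@H](C(=O)OC)C[C@H]32 | intermediate
14 | methyl (2R,4aR,8R,8aR)-8-hydroxy-4a,8-dimethyldecahydronaphthalene-2-carboxylate | O[C@]2(C)CCC[C@]3(C)CC[C@@H](C(=O)OC)C[C@H]32 | intermediate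
15 | 2-bromo-4-chloro-1-iodobenzene | Clc1ccc(I)c(Br)c1 | starting material
16 | 1,3,5-trimethoxybenzene | COc1cc(OC)cc(OC)c1 | starting material
17 | [(2-bromo-4-chlorophenyl)(hydroxy)-λ3-iodanyl] 4-methylbenzenesulfonate | Cc1ccc(S(=O)(=O)OI(O)c2ccc(Cl)cc2Br)cc1 | intermediate
18 | (2-bromo-4-chlorophenyl)(2,4,6-trimethoxyphenyl)iodonium 4-methylbenzenesulfonate | COc1cc(OC)c([I+]c2ccc(Cl)cc2Br)c(OC)c1.Cc1ccc(S(=O)(=O)[O-])cc1 | intermediate
19 | sodium (1R,4aR,7R,8aR)-7-(methoxycarbonyl)-1,4a-dimethyldecahydronaphthalen-1-olate | [Na+].[O-][C@]2(C)CCC[C@]3(C)CC[C@@H](C(=O)OC)C[C@H]32 | intermediate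
20 | methyl (2R,4aR,8R,8aR)-8-(2-bromo-4-chlorophenoxy)-4a,8-dimethyldecahydronaphthalene-2-carboxylate | Clc1ccc(O[C@]2(C)CCC[C@]3(C)CC[C@@H](C(=O)OC)C[C@H]32)c(Br)c1 | intermediate
21 | 1-[(2R,4aR,8R,8aR)-8-(2-bromo-4-chlorophenoxy)-4a,8-dimethyldecahydronaphthalen-2-yl]ethan-1-one | Clc1ccc(O[C@]2(C)CCC[C@]3(C)CC[C@@H](C(C)=O)C[C@H]32)c(Br)c1 | intermediate
22 | 2-[(2R,4aR,8R,8aR)-8-(2-bromo-4-chlorophenoxy)-4a,8-dimethyldecahydronaphthalen-2-yl]propan-2-ol | Clc1ccc(O[C@]2(C)CCC[C@]3(C)CC[C@@H](C(C)(C)O)C[C@H]32)c(Br)c1 | intermediate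
23 | 4-bromo-2-(prop-2-en-1-yl)phenol | C=CCc1cc(Br)ccc1O | starting material
24 | bis(pinacolato)diboron | CC1(C)OB(B2OC(C)(C)C(C)(C)O2)OC1(C)C | starting material
25 | 2-(prop-2-en-1-yl)-4-(4,4,5,5-tetramethyl-1,3,2-dioxaborolan-2-yl)phenol | C=CCc1cc(B2OC(C)(C)C(C)(C)O2)ccc1O | intermediate
26 | 2-[(2R,4aR,8R,8aR)-8-{[5-chloro-4'-hydroxy-3'-(prop-2-en-1-yl)-[1,1'-biphenyl]-2-yl]oxy}-4a,8-dimethyldecahydronaphthalen-2-yl]propan-2-ol | Clc1ccc(O[C@]2(C)CCC[C@]3(C)CC[C@@H](C(C)(C)O)C[C@H]32)c(-c2ccc(O)c(CC=C)c2)c1 | intermediate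
27 | 4,4,5,5-tetramethyl-2-(prop-2-en-1-yl)-1,3,2-dioxaborolane | C=CCB1OC(C)(C)C(C)(C)O1 | starting material
28 | 2-[(2R,4aR,8R,8aR)-8-{[4'-hydroxy-3',5-di(prop-2-en-1-yl)-[1,1'-biphenyl]-2-yl]oxy}-4a,8-dimethyldecahydronaphthalen-2-yl]propan-2-ol | C=CCc1ccc(O[C@]2(C)CCC[C@]3(C)CC[C@@H](C(C)(C)O)C[C@H]32)c(-c2ccc(O)c(CC=C)c2)c1 | target

**Totals**

Total: 14 steps. Longest linear sequence: 12 steps (steps 1–8, 10, 11, 13 and 14); steps 9 and 12 prepare the two coupling partners.

**Risks and fallbacks**

The three steps most likely to fail are, in order of risk, step 5, step 10 and step 2.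

Risk 1 (step 5). The electron-poor diene may turn over slowly on the chiral Lewis acid, so that the uncatalysed racemic cyclisation and intermolecular dimerisation compete, and endo (trans-fusion) or facial selectivity may erode. The fallback sets out from compound 7 and comes back to the route at compound 8, replacing asymmetric catalysis by resolution. Cyclisation with the achiral Lewis acid Me2AlCl (CH2Cl2, −78 to −20 °C) should give racemic trans-fused methyl 4a-formyl-8-methylidene-3,4,4a,5,6,7,8,8a-octahydronaphthalene-2-carboxylate F1. NaBH4 (MeOH, 0 °C) should reduce only the aldehyde to racemic trans-fused methyl 4a-(hydroxymethyl)-8-methylidene-3,4,4a,5,6,7,8,8a-octahydronaphthalene-2-carboxylate F2. Acylation with (1S,4R)-camphanic chloride (Et3N, DMAP, CH2Cl2) should give two diastereomeric esters, methyl (4aS,8aS)-8-methylidene-4a-({[(1S,4R)-4,7,7-trimethyl-3-oxo-2-oxabicyclo[2.2.1]heptane-1-carbonyl]oxy}methyl)-3,4,4a,5,6,7,8,8a-octahydronaphthalene-2-carboxylate F3 and methyl (4aR,8aR)-8-methylidene-4a-({[(1S,4R)-4,7,7-trimethyl-3-oxo-2-oxabicyclo[2.2.1]heptane-1-carbonyl]oxy}methyl)-3,4,4a,5,6,7,8,8a-octahydronaphthalene-2-carboxylate F4, which are separated by chromatography or crystallisation, the latter being set aside. K2CO3 in MeOH should release methyl (4aS,8aS)-4a-(hydroxymethyl)-8-methylidene-3,4,4a,5,6,7,8,8a-octahydronaphthalene-2-carboxylate F5 from the wanted ester, and Dess–Martin oxidation then returns compound 8.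

Risk 2 (step 10). Arylation of the hindered equatorial tertiary alkoxide may be slower than base-induced aryne formation from the iodonium salt or enolisation of the ester. The fallback sets out from compound 14 and comes back to the route at compound 20, replacing ligand coupling by nucleophilic aromatic substitution. The potassium alkoxide (KHMDS, THF/DMF, 0 °C) with 2-bromo-1-fluoro-4-nitrobenzene should give methyl (2R,4aR,8R,8aR)-8-(2-bromo-4-nitrophenoxy)-4a,8-dimethyldecahydronaphthalene-2-carboxylate F6. Fe/NH4Cl (EtOH/H2O, 70 °C) should reduce the nitro group to give methyl (2R,4aR,8R,8aR)-8-(4-amino-2-bromophenoxy)-4a,8-dimethyldecahydronaphthalene-2-carboxylate F7. Non-aqueous Sandmeyer chlorination (tBuONO, CuCl2, MeCN, 60 °C) then gives compound 20.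

Risk 3 (step 2). The 2-bromoacrylate may polymerise or decompose under base, the allylpalladium intermediate may be trapped before β-hydride elimination, and the product may undergo Diels–Alder dimerisation at the reaction temperature. The fallback sets out from compound 1 and comes back to the route at compound 4, replacing the Heck reaction by boron chemistry. Cross enyne metathesis of compound 1 with 2-ethenyl-4,4,5,5-tetramethyl-1,3,2-dioxaborolane ((H2IMes)(PCy3)Cl2Ru=CHPh, CH2Cl2, 40 °C) should give, after removal of any (Z) isomer, (7E)-6-methylidene-8-(4,4,5,5-tetramethyl-1,3,2-dioxaborolan-2-yl)oct-7-en-1-ol F8. Suzuki–Miyaura coupling with compound 3 (Pd(PPh3)4, CsF, THF, rt) then gives compound 4.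

Further compounds
F1 | step 5 | racemic trans-fused methyl 4a-formyl-8-methylidene-3,4,4a,5,6,7,8,8a-octahydronaphthalene-2-carboxylate (8 and its mirror image) | C=C2CCC[C@]3(C=O)CCC(C(=O)OC)=C[C@H]32.C=C2CCC[C@@]3(C=O)CCC(C(=O)OC)=C[C@@H]32
F2 | step 5 | racemic trans-fused methyl 4a-(hydroxymethyl)-8-methylidene-3,4,4a,5,6,7,8,8a-octahydronaphthalene-2-carboxylate | C=C2CCC[C@]3(CO)CCC(C(=O)OC)=C[C@H]32.C=C2CCC[C@@]3(CO)CCC(C(=O)OC)=C[C@@H]32
F3 | step 5 | methyl (4aS,8aS)-8-methylidene-4a-({[(1S,4R)-4,7,7-trimethyl-3-oxo-2-oxabicyclo[2.2.1]heptane-1-carbonyl]oxy}methyl)-3,4,4a,5,6,7,8,8a-octahydronaphthalene-2-carboxylate | C=C2CCC[C@]3(COC(=O)[C@]4(OC5=O)CC[C@]5(C)C4(C)C)CCC(C(=O)OC)=C[C@H]32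
F4 | step 5 | methyl (4aR,8aR)-8-methylidene-4a-({[(1S,4R)-4,7,7-trimethyl-3-oxo-2-oxabicyclo[2.2.1]heptane-1-carbonyl]oxy}methyl)-3,4,4a,5,6,7,8,8a-octahydronaphthalene-2-carboxylate | C=C2CCC[C@@]3(COC(=O)[C@]4(OC5=O)CC[C@]5(C)C4(C)C)CCC(C(=O)OC)=C[C@@H]32
F5 | step 5 | methyl (4aS,8aS)-4a-(hydroxymethyl)-8-methylidene-3,4,4a,5,6,7,8,8a-octahydronaphthalene-2-carboxylate | C=C2CCC[C@]3(CO)CCC(C(=O)OC)=C[C@H]32
F6 | step 10 | methyl (2R,4aR,8R,8aR)-8-(2-bromo-4-nitrophenoxy)-4a,8-dimethyldecahydronaphthalene-2-carboxylate | [O-][N+](=O)c1ccc(O[C@]2(C)CCC[C@]3(C)CC[C@@H](C(=O)OC)C[C@H]32)c(Br)c1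
F7 | step 10 | methyl (2R,4aR,8R,8aR)-8-(4-amino-2-bromophenoxy)-4a,8-dimethyldecahydronaphthalene-2-carboxylate | Nc1ccc(O[C@]2(C)CCC[C@]3(C)CC[C@@H](C(=O)OC)C[C@H]32)c(Br)c1
F8 | step 2 | (7E)-6-methylidene-8-(4,4,5,5-tetramethyl-1,3,2-dioxaborolan-2-yl)oct-7-en-1-ol | OCCCCCC(=C)/C=C/B1OC(C)(C)C(C)(C)O1
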